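**Strategy.** Ring atoms are numbered C1 (acetoxy carbon) to C11 (CMe2 carbon). The plan rests on cutting the eleven-membered carbocycle at the C7–C8 single bond, the point where the E-trisubstituted C6=C7 alkene meets the saturated C8–C10 tether to quaternary C11. In one operation, 9-BBN hydroboration of a terminal C8=C9 alkene and intramolecular B-alkyl Suzuki–Miyaura coupling with a C7 alkenyl iodide form this bond, close the ring and carry the E geometry over unchanged. The precursor is an acyclic dodecatriene that already holds the (Z)-C2=C3 alkene and both carbinol centres, C1 as PMB ether and C4 as TBS ether.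

Key step: step 12

Assumption: pent-3-yn-1-ol and 4-(tert-butyldimethylsilyloxy)benzoic acid are taken as purchasable; macrocycles are named with the ring numbering above (PMB = 4-methoxybenzyl, TBS = tert-butyldimethylsilyl).

Step 1
Reactants: 1 2,2-dimethylpent-4-enal; 2 1-propynylmagnesium bromide
Product: 3 rac-4,4-dimethyloct-1-en-6-yn-5-ol
Conditions: THF, −78 → 0 °C; then H2O
Reagents that add atoms: none
Why: 1,2-addition of an alkynyl Grignard reagent to an aldehyde that has no α-hydrogen should give the propargylic alcohol cleanly as a racemate, the stereocentre being set in step 3.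

Step 2
Reactants: 3 rac-4,4-dimethyloct-1-en-6-yn-5-ol
Product: 4 4,4-dimethyloct-1-en-6-yn-5-one
Conditions: Dess–Martin periodinane, CH2Cl2, 0 °C → rt
Reagents that add atoms: none
Why: Dess–Martin oxidation of a secondary propargylic alcohol should give the ynone without touching the alkyne or the terminal alkene.

Step 3
Reactants: 4 4,4-dimethyloct-1-en-6-yn-5-one
Product: 5 (S)-4,4-dimethyloct-1-en-6-yn-5-ol
Conditions: (S)-1-methyl-3,3-diphenyltetrahydro-1H,3H-pyrrolo[1,2-c][1,3,2]oxazaborole (0.5 equiv), catecholborane (1.5 equiv), CH2Cl2, −78 → −40 °C; aqueous work-up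
Reagents that add atoms: none
Why: Corey–Bakshi–Shibata reduction, in which the quaternary C11 substituent acts as the large group and the slim propynyl group as the small one, should deliver hydride to the face that gives the (S)-alcohol (alkynyl outranks the quaternary carbon in the CIP order), and catecholborane is chosen because it does not hydroborate the terminal alkene at low temperature.

Step 4
Reactants: 5 (S)-4,4-dimethyloct-1-en-6-yn-5-ol
Product: 7 (5R,6Z)-7-iodo-4,4-dimethylocta-1,6-dien-5-ol, via sodium alkenylaluminate 6 (not isolated)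
Conditions: NaAlH2(OCH2CH2OMe)2 (1.5 equiv), THF, 0 °C → rt; then I2 in THF, −78 °C, added until the colour just persists; cold aqueous work-up
Reagents that add atoms: iodine, II
Why: hydroxyl-directed trans-hydroalumination of the propargylic alcohol places hydride on C2 and aluminium on C3 in a five-membered alkoxyaluminate, and iodinolysis of the C–Al bond with retention should give the Z-iodide (iodine cis to the carbinol carbon) with the stereocentre untouched (its descriptor changes from S to R only because the CIP ranking of the neighbours changes), the low temperature keeping the distal terminal alkene out of iodoetherification.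

Step 5
Reactants: 7 (5R,6Z)-7-iodo-4,4-dimethylocta-1,6-dien-5-ol
Product: 8 (5R,6Z)-7-iodo-5-(4-methoxybenzyloxy)-4,4-dimethylocta-1,6-diene
Conditions: NaH, 4-methoxybenzyl chloride, Bu4NI (cat.), THF/DMF, 0 °C → rt
Reagents that add atoms: 4-methoxybenzyl chloride, COc1ccc(CCl)cc1
Why: Williamson etherification of the sodium alkoxide with iodide catalysis should protect the hindered C1 hydroxyl as an ether that survives organolithium, borane and palladium chemistry, with no bond to the stereocentre broken.

Step 6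
Reactants: 9 pent-3-yn-1-ol
Product: 11 (E)-4-iodopent-3-en-1-ol, via alkenylzirconocene chloride 10 (not isolated)
Conditions: Cp2Zr(H)Cl (2.5 equiv), THF, rt → 45 °C; then I2, THF, 0 °C; aqueous work-up
Reagents that add atoms: iodine, II
Why: syn-hydrozirconation of the internal alkyne with excess zirconocene chloride hydride (the first equivalent is consumed by the hydroxyl group) should equilibrate zirconium to the less hindered methyl-bearing carbon, and iodinolysis with retention then fixes the E geometry (iodine trans to the CH2CH2OH chain).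

Step 7
Reactants: 11 (E)-4-iodopent-3-en-1-ol
Product: 12 (E)-4-iodopent-3-enal
Conditions: Dess–Martin periodinane, NaHCO3, CH2Cl2, 0 °C; used at once without chromatography
Reagents that add atoms: none
Why: buffered Dess–Martin oxidation of the primary alcohol under near-neutral conditions should give the β,γ-unsaturated aldehyde without moving the double bond into conjugation or harming the alkenyl iodide.

Step 8
Reactants: 8 (5R,6Z)-7-iodo-5-(4-methoxybenzyloxy)-4,4-dimethylocta-1,6-diene; 12 (E)-4-iodopent-3-enal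
Product: 15 (2E,6Z,8R)-2-iodo-8-(4-methoxybenzyloxy)-6,9,9-trimethyldodeca-2,6,11-trien-5-ol (both C5 epimers), via Z-alkenyllithium 13 (not isolated), via Z-alkenylcerium dichloride 14 (not isolated)
Conditions: 8, t-BuLi (2.1 equiv), Et2O, −78 °C; anhydrous CeCl3 (THF slurry), −78 °C; then 12, −78 °C; H2O
Reagents that add atoms: none
Why: iodine–lithium exchange with retention of the Z geometry, transmetalation to the weakly basic organocerium reagent and 1,2-addition to the aldehyde should form the C3–C4 bond without enolising the aldehyde or exchanging its alkenyl iodide, the new carbinol centre being left uncontrolled here and fixed in steps 9 and 10.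

Step 9
Reactants: 15 (2E,6Z,8R)-2-iodo-8-(4-methoxybenzyloxy)-6,9,9-trimethyldodeca-2,6,11-trien-5-ol
Product: 16 (2E,6Z,8R)-2-iodo-8-(4-methoxybenzyloxy)-6,9,9-trimethyldodeca-2,6,11-trien-5-one
Conditions: Dess–Martin periodinane, NaHCO3, CH2Cl2, 0 °C
Reagents that add atoms: none
Why: Dess–Martin oxidation should converge both allylic alcohol epimers on one enone, the buffered conditions avoiding migration of the C6=C7 bond (ring numbering) and Z→E isomerisation of C2=C3.

Step 10
Reactants: 16 (2E,6Z,8R)-2-iodo-8-(4-methoxybenzyloxy)-6,9,9-trimethyldodeca-2,6,11-trien-5-one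
Product: 17 (2E,5R,6Z,8R)-2-iodo-8-(4-methoxybenzyloxy)-6,9,9-trimethyldodeca-2,6,11-trien-5-ol
Conditions: (S)-1-methyl-3,3-diphenyltetrahydro-1H,3H-pyrrolo[1,2-c][1,3,2]oxazaborole (1.0 equiv), catecholborane (2 equiv), toluene, −78 °C; aqueous work-up
Reagents that add atoms: none
Why: Corey–Bakshi–Shibata reduction with the α-methylalkenyl group as the large and the C5 methylene (ring numbering) as the small substituent should set the ring C4 carbinol as R under reagent control (the oxazaborolidine is used stoichiometrically to override any bias from C1), while catecholborane leaves the terminal alkene and the alkenyl iodide alone.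

Step 11
Reactants: 17 (2E,5R,6Z,8R)-2-iodo-8-(4-methoxybenzyloxy)-6,9,9-trimethyldodeca-2,6,11-trien-5-ol
Product: 18 (2E,5R,6Z,8R)-5-(tert-butyldimethylsilyloxy)-2-iodo-8-(4-methoxybenzyloxy)-6,9,9-trimethyldodeca-2,6,11-triene
Conditions: TBSOTf, 2,6-lutidine, CH2Cl2, −78 °C
Reagents that add atoms: tert-butyldimethylsilyl trifluoromethanesulfonate, CC(C)(C)[Si](C)(C)OS(=O)(=O)C(F)(F)F
Why: silylation of the hindered allylic alcohol with the silyl triflate and a non-nucleophilic base should proceed without breaking any bond to a stereocentre and gives an ether, not an ionisable allylic ester, for the palladium step.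

Step 12
Reactants: 18 (2E,5R,6Z,8R)-5-(tert-butyldimethylsilyloxy)-2-iodo-8-(4-methoxybenzyloxy)-6,9,9-trimethyldodeca-2,6,11-triene
Product: 20 (1R,2Z,4R,6E)-4-(tert-butyldimethylsilyloxy)-1-(4-methoxybenzyloxy)-3,7,11,11-tetramethylcycloundeca-2,6-diene, via B-alkyl-9-BBN 19 (not isolated)
Conditions: 9-borabicyclo[3.3.1]nonane (9-BBN, 2 equiv), THF, rt; then slow addition (syringe pump) to Pd(dppf)Cl2 (dppf = 1,1'-bis(diphenylphosphino)ferrocene, 0.2 equiv), AsPh3 (0.4 equiv), Cs2CO3 (3 equiv), DMF/THF/H2O, 50 °C, final concentration about 2 mM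
Reagents that add atoms: none
Why: 9-BBN should add anti-Markovnikov to the monosubstituted C8=C9 alkene only, since the two trisubstituted alkenes and the alkenyl iodide react far more slowly, giving the primary C8 alkylborane and leaving just a hydrogen on C9. Zerovalent palladium formed in situ inserts into the C7–I bond, the base-activated borane transfers its primary alkyl group to palladium, and reductive elimination forms C7–C8 with retention of the E geometry. The closest known reaction type is the intramolecular B-alkyl Suzuki–Miyaura macrocyclisation of alkenyl iodides with alkyl-9-BBN reagents, an established way to close medium and large carbocycles. The eleven-membered ring closes head-to-tail between the chain termini C7 and C8 by reductive elimination from a twelve-membered palladacycle; no stereocentre is created, and C1 and C4 lie away from the reacting carbons. The step needs ring closure to outrun oligomerisation and β-hydride elimination, which high dilution with slow addition, the wide-bite-angle dppf ligand and the turn built into the chain by the Z-C2=C3 alkene and the gem-dimethyl group at C11 should secure. Ether protection at the allylic C1 and C4 oxygens prevents ionisation to π-allylpalladium species.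

Step 13
Reactants: 20 (1R,2Z,4R,6E)-4-(tert-butyldimethylsilyloxy)-1-(4-methoxybenzyloxy)-3,7,11,11-tetramethylcycloundeca-2,6-diene
Product: 21 (1R,2Z,4R,6E)-1-(4-methoxybenzyloxy)-3,7,11,11-tetramethylcycloundeca-2,6-dien-4-ol
Conditions: Bu4NF, THF, 0 °C → rt; H2O
Reagents that add atoms: none
Why: fluoride cleavage of the secondary silyl ether should be clean at this stage because the molecule carries no ester that could migrate or be cleaved, and the PMB ether is inert to fluoride.

Step 14
Reactants: 21 (1R,2Z,4R,6E)-1-(4-methoxybenzyloxy)-3,7,11,11-tetramethylcycloundeca-2,6-dien-4-ol; 22 4-(tert-butyldimethylsilyloxy)benzoic acid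
Product: 23 (1R,2Z,4R,6E)-1-(4-methoxybenzyloxy)-3,7,11,11-tetramethylcycloundeca-2,6-dien-4-yl 4-(tert-butyldimethylsilyloxy)benzoate
Conditions: N-(3-dimethylaminopropyl)-N'-ethylcarbodiimide hydrochloride (EDC·HCl), 4-(dimethylamino)pyridine, CH2Cl2, 0 °C → rt
Reagents that add atoms: none
Why: Steglich esterification through the acylpyridinium ion acylates the C4 oxygen without breaking the C4–O bond, so the R configuration should be retained, and the phenol is masked as its silyl ether to prevent self-acylation.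

Step 15
Reactants: 23 (1R,2Z,4R,6E)-1-(4-methoxybenzyloxy)-3,7,11,11-tetramethylcycloundeca-2,6-dien-4-yl 4-(tert-butyldimethylsilyloxy)benzoate
Product: 24 (1R,2Z,4R,6E)-1-hydroxy-3,7,11,11-tetramethylcycloundeca-2,6-dien-4-yl 4-(tert-butyldimethylsilyloxy)benzoate
Conditions: DDQ (2,3-dichloro-5,6-dicyano-1,4-benzoquinone, 1.3 equiv), CH2Cl2/pH 7 buffer, 0 °C
Reagents that add atoms: none
Why: oxidative PMB cleavage (hydride abstraction to the oxocarbenium ion, then hydrolysis) should free the C1 hydroxyl while the electron-poor aroyl ester, the aryl silyl ether and both trisubstituted alkenes stay intact, and an aroyl group is unlikely to migrate to the hindered neopentylic oxygen.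

Step 16
Reactants: 24 (1R,2Z,4R,6E)-1-hydroxy-3,7,11,11-tetramethylcycloundeca-2,6-dien-4-yl 4-(tert-butyldimethylsilyloxy)benzoate
Product: 25 (1R,2Z,4R,6E)-1-acetoxy-3,7,11,11-tetramethylcycloundeca-2,6-dien-4-yl 4-(tert-butyldimethylsilyloxy)benzoate
Conditions: Ac2O, Et3N, 4-(dimethylamino)pyridine, CH2Cl2, rt
Reagents that add atoms: acetic anhydride, CC(=O)OC(C)=O
Why: nucleophilic-catalysed acetylation should acylate even the neopentylic secondary alcohol with retention at C1, the aryl silyl ether and the benzoate being stable to these conditions.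

Step 17
Reactants: 25 (1R,2Z,4R,6E)-1-acetoxy-3,7,11,11-tetramethylcycloundeca-2,6-dien-4-yl 4-(tert-butyldimethylsilyloxy)benzoate
Product: 26 (1R,2Z,4R,6E)-1-acetoxy-3,7,11,11-tetramethylcycloundeca-2,6-dien-4-yl 4-hydroxybenzoate (target)
Conditions: Bu4NF, AcOH (1:1), THF, 0 °C
Reagents that add atoms: none
Why: an aryl silyl ether is cleaved by buffered fluoride at 0 °C far faster than esters react, so the phenol should be released with the acetate and the benzoate untouched.

**Compound list**

1 | 2,2-dimethylpent-4-enal | C=CCC(C)(C)C=O | starting material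
2 | 1-propynylmagnesium bromide | CC#C[Mg]Br | starting material
3 | rac-4,4-dimethyloct-1-en-6-yn-5-ol | CC#CC(O)C(C)(C)CC=C | intermediate
4 | 4,4-dimethyloct-1-en-6-yn-5-one | CC#CC(=O)C(C)(C)CC=C | intermediate
5 | (S)-4,4-dimethyloct-1-en-6-yn-5-ol | CC#C[C@@H](O)C(C)(C)CC=C | intermediate
6 | sodium cyclic alkenyl(alkoxy)bis(2-methoxyethoxy)aluminate from 5 (not isolated) | [Na+].CC1=C[C@H](C(C)(C)CC=C)O[Al-]1(OCCOC)OCCOC | intermediate
7 | (5R,6Z)-7-iodo-4,4-dimethylocta-1,6-dien-5-ol | I/C(C)=C\[C@@H](O)C(C)(C)CC=C | intermediate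
8 | (5R,6Z)-7-iodo-5-(4-methoxybenzyloxy)-4,4-dimethylocta-1,6-diene | I/C(C)=C\[C@@H](OCc1ccc(OC)cc1)C(C)(C)CC=C | intermediate
9 | pent-3-yn-1-ol | CC#CCCO | starting material
10 | (E)-alkenylzirconocene chloride of pent-3-yn-1-ol, O-zirconated, cyclopentadienyl drawn σ-bonded (not isolated) | C/C(=C\CCO[Zr](Cl)(C1C=CC=C1)C1C=CC=C1)[Zr](Cl)(C1C=CC=C1)C1C=CC=C1 | intermediate
11 | (E)-4-iodopent-3-en-1-ol | I/C(C)=C/CCO | intermediate
12 | (E)-4-iodopent-3-enal | I/C(C)=C/CC=O | intermediate
13 | Z-alkenyllithium from 8, lithium in place of iodine (not isolated) | [Li]/C(C)=C\[C@@H](OCc1ccc(OC)cc1)C(C)(C)CC=C | intermediate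
14 | Z-alkenylcerium dichloride from 13 (not isolated) | Cl[Ce](Cl)/C(C)=C\[C@@H](OCc1ccc(OC)cc1)C(C)(C)CC=C | intermediate
15 | (2E,6Z,8R)-2-iodo-8-(4-methoxybenzyloxy)-6,9,9-trimethyldodeca-2,6,11-trien-5-ol, both C5 epimers | I/C(C)=C/CC(O)/C(C)=C\[C@@H](OCc1ccc(OC)cc1)C(C)(C)CC=C | intermediate
16 | (2E,6Z,8R)-2-iodo-8-(4-methoxybenzyloxy)-6,9,9-trimethyldodeca-2,6,11-trien-5-one | I/C(C)=C/CC(=O)/C(C)=C\[C@@H](OCc1ccc(OC)cc1)C(C)(C)CC=C | intermediate
17 | (2E,5R,6Z,8R)-2-iodo-8-(4-methoxybenzyloxy)-6,9,9-trimethyldodeca-2,6,11-trien-5-ol | I/C(C)=C/C[C@@H](O)/C(C)=C\[C@@H](OCc1ccc(OC)cc1)C(C)(C)CC=C | intermediate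
18 | (2E,5R,6Z,8R)-5-(tert-butyldimethylsilyloxy)-2-iodo-8-(4-methoxybenzyloxy)-6,9,9-trimethyldodeca-2,6,11-triene | I/C(C)=C/C[C@@H](O[Si](C)(C)C(C)(C)C)/C(C)=C\[C@@H](OCc1ccc(OC)cc1)C(C)(C)CC=C | intermediate
19 | B-alkyl-9-BBN from 18, boron on the former terminal carbon (ring C8) (not isolated) | I/C(C)=C/C[C@@H](O[Si](C)(C)C(C)(C)C)/C(C)=C\[C@@H](OCc1ccc(OC)cc1)C(C)(C)CCCB1C2CCCC1CCC2 | intermediate
20 | (1R,2Z,4R,6E)-4-(tert-butyldimethylsilyloxy)-1-(4-methoxybenzyloxy)-3,7,11,11-tetramethylcycloundeca-2,6-diene | COc1ccc(CO[C@@H]2/C=C(/C)[C@H](O[Si](C)(C)C(C)(C)C)C/C=C(\C)CCCC2(C)C)cc1 | intermediate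
21 | (1R,2Z,4R,6E)-1-(4-methoxybenzyloxy)-3,7,11,11-tetramethylcycloundeca-2,6-dien-4-ol | COc1ccc(CO[C@@H]2/C=C(/C)[C@H](O)C/C=C(\C)CCCC2(C)C)cc1 | intermediate
22 | 4-(tert-butyldimethylsilyloxy)benzoic acid | CC(C)(C)[Si](C)(C)Oc1ccc(cc1)C(=O)O | starting material
23 | (1R,2Z,4R,6E)-1-(4-methoxybenzyloxy)-3,7,11,11-tetramethylcycloundeca-2,6-dien-4-yl 4-(tert-butyldimethylsilyloxy)benzoate | COc1ccc(CO[C@@H]2/C=C(/C)[C@H](OC(=O)c3ccc(O[Si](C)(C)C(C)(C)C)cc3)C/C=C(\C)CCCC2(C)C)cc1 | intermediate
24 | (1R,2Z,4R,6E)-1-hydroxy-3,7,11,11-tetramethylcycloundeca-2,6-dien-4-yl 4-(tert-butyldimethylsilyloxy)benzoate | O[C@@H]1/C=C(/C)[C@H](OC(=O)c2ccc(O[Si](C)(C)C(C)(C)C)cc2)C/C=C(\C)CCCC1(C)C | intermediate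
25 | (1R,2Z,4R,6E)-1-acetoxy-3,7,11,11-tetramethylcycloundeca-2,6-dien-4-yl 4-(tert-butyldimethylsilyloxy)benzoate | CC(=O)O[C@@H]1/C=C(/C)[C@H](OC(=O)c2ccc(O[Si](C)(C)C(C)(C)C)cc2)C/C=C(\C)CCCC1(C)C | intermediate
26 | (1R,2Z,4R,6E)-1-acetoxy-3,7,11,11-tetramethylcycloundeca-2,6-dien-4-yl 4-hydroxybenzoate | CC(=O)O[C@@H]1/C=C(/C)[C@H](OC(=O)c2ccc(O)cc2)C/C=C(\C)CCCC1(C)C | target

**Step count.** Total: 17 steps. Longest linear sequence: 15 steps (steps 1–5, then 8–17); the side branch (steps 6–7) has 2 steps.

**Steps most likely to fail**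

1. Step 12. The alkylborane may couple between molecules (oligomerisation), or be lost by β-hydride elimination or protodeboronation, before the strained eleven-membered ring can close. The fallback sets out from 5 and 11 and comes back at 21; it makes C7–C8 intermolecularly and closes the ring at C3–C4 instead.
   - 11 would be silylated (TBSCl, imidazole, DMF) to (E)-tert-butyl[(4-iodopent-3-en-1-yl)oxy]dimethylsilane F1.
   - 5 would be treated with 9-BBN (2.2 equiv, THF), which converts the hydroxyl into its borinate and adds to the terminal alkene in preference to the internal alkyne, to give the O,C-bis(9-borabicyclononyl) adduct F2.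
   - F2 would be coupled in the same flask with F1 (Pd(dppf)Cl2, AsPh3, Cs2CO3, DMF/THF/H2O, rt) to give (4S,9E)-12-(tert-butyldimethylsilyloxy)-5,5,9-trimethyldodec-9-en-2-yn-4-ol F3.
   - Trans-hydroalumination and iodination as in step 4 should give (2Z,4R,9E)-12-(tert-butyldimethylsilyloxy)-2-iodo-5,5,9-trimethyldodeca-2,9-dien-4-ol F4.
   - PMB protection as in step 5 should give the 4-(4-methoxybenzyl) ether of F4, (2Z,4R,9E)-12-(tert-butyldimethylsilyloxy)-2-iodo-4-(4-methoxybenzyloxy)-5,5,9-trimethyldodeca-2,9-diene F5.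
   - Bu4NF would free the primary alcohol (3E,9R,10Z)-11-iodo-9-(4-methoxybenzyloxy)-4,8,8-trimethyldodeca-3,10-dien-1-ol F6, and buffered Dess–Martin oxidation would give (3E,9R,10Z)-11-iodo-9-(4-methoxybenzyloxy)-4,8,8-trimethyldodeca-3,10-dienal F7.
   - An intramolecular Nozaki–Hiyama–Kishi reaction (CrCl2, NiCl2 cat., DMSO/THF, high dilution) would close the ring between C3 and C4. The (4R)-carbinol is 21; it would be separated by chromatography from its C4 epimer (1R,2Z,4S,6E)-1-(4-methoxybenzyloxy)-3,7,11,11-tetramethylcycloundeca-2,6-dien-4-ol F8, and the route continues with step 14.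

2. Step 8. The labile β,γ-unsaturated aldehyde may be enolised by the organometallic reagent, or its double bond may migrate into conjugation during preparation and handling, so that the C3–C4 bond forms incompletely. The fallback sets out from 11 and 8 and comes back at 16.
   - 11 would be oxidised with 2,2,6,6-tetramethylpiperidin-1-oxyl (cat.) and PhI(OAc)2 in MeCN/H2O to the stable (E)-4-iodopent-3-enoic acid F9.
   - F9 would be converted (EDC·HCl, MeNHOMe·HCl, N-methylmorpholine, CH2Cl2) into the N-methoxy-N-methylamide (E)-4-iodo-N-methoxy-N-methylpent-3-enamide F10, a storable acyl donor much less acidic than the aldehyde.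
   - Alkenyllithium 13, generated from 8 as in step 8, would be added to F10 at −78 °C. The chelated tetrahedral adduct should collapse on work-up to enone 16 directly, which also makes step 9 unnecessary.

3. Step 10. Facial selectivity may be poor, because the Z-enone is twisted out of conjugation and the resident C1 stereocentre may oppose the catalyst. The fallback sets out from 15 and comes back at 17.
   - The C5 epimers of 15 from step 8 would be separated by chromatography; the (5R)-epimer is 17.
   - The other epimer, (2E,5S,6Z,8R)-2-iodo-8-(4-methoxybenzyloxy)-6,9,9-trimethyldodeca-2,6,11-trien-5-ol F11, would be inverted by a Mitsunobu reaction (4-nitrobenzoic acid, PPh3, diisopropyl azodicarboxylate, toluene, 0 °C) to (2E,5R,6Z,8R)-2-iodo-8-(4-methoxybenzyloxy)-6,9,9-trimethyldodeca-2,6,11-trien-5-yl 4-nitrobenzoate F12.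
   - Methanolysis of F12 (K2CO3, MeOH) should give 17; steps 9 and 10 are then not needed.

**Further compounds**

F1 | step 12 | (E)-tert-butyl[(4-iodopent-3-en-1-yl)oxy]dimethylsilane | I/C(C)=C/CCO[Si](C)(C)C(C)(C)C
F2 | step 12 | O,C-bis(9-borabicyclononyl) adduct of 5 | CC#C[C@@H](OB1C2CCCC1CCC2)C(C)(C)CCCB1C2CCCC1CCC2
F3 | step 12 | (4S,9E)-12-(tert-butyldimethylsilyloxy)-5,5,9-trimethyldodec-9-en-2-yn-4-ol | CC#C[C@@H](O)C(C)(C)CCC/C(C)=C/CCO[Si](C)(C)C(C)(C)C
F4 | step 12 | (2Z,4R,9E)-12-(tert-butyldimethylsilyloxy)-2-iodo-5,5,9-trimethyldodeca-2,9-dien-4-ol | I/C(C)=C\[C@@H](O)C(C)(C)CCC/C(C)=C/CCO[Si](C)(C)C(C)(C)C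
F5 | step 12 | (2Z,4R,9E)-12-(tert-butyldimethylsilyloxy)-2-iodo-4-(4-methoxybenzyloxy)-5,5,9-trimethyldodeca-2,9-diene | I/C(C)=C\[C@@H](OCc1ccc(OC)cc1)C(C)(C)CCC/C(C)=C/CCO[Si](C)(C)C(C)(C)C
F6 | step 12 | (3E,9R,10Z)-11-iodo-9-(4-methoxybenzyloxy)-4,8,8-trimethyldodeca-3,10-dien-1-ol | I/C(C)=C\[C@@H](OCc1ccc(OC)cc1)C(C)(C)CCC/C(C)=C/CCO
F7 | step 12 | (3E,9R,10Z)-11-iodo-9-(4-methoxybenzyloxy)-4,8,8-trimethyldodeca-3,10-dienal | I/C(C)=C\[C@@H](OCc1ccc(OC)cc1)C(C)(C)CCC/C(C)=C/CC=O
F8 | step 12 | (1R,2Z,4S,6E)-1-(4-methoxybenzyloxy)-3,7,11,11-tetramethylcycloundeca-2,6-dien-4-ol | COc1ccc(CO[C@@H]2/C=C(/C)[C@@H](O)C/C=C(\C)CCCC2(C)C)cc1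
F9 | step 8 | (E)-4-iodopent-3-enoic acid | I/C(C)=C/CC(=O)O
F10 | step 8 | (E)-4-iodo-N-methoxy-N-methylpent-3-enamide | I/C(C)=C/CC(=O)N(C)OC
F11 | step 10 | (2E,5S,6Z,8R)-2-iodo-8-(4-methoxybenzyloxy)-6,9,9-trimethyldodeca-2,6,11-trien-5-ol | I/C(C)=C/C[C@H](O)/C(C)=C\[C@@H](OCc1ccc(OC)cc1)C(C)(C)CC=C
F12 | step 10 | (2E,5R,6Z,8R)-2-iodo-8-(4-methoxybenzyloxy)-6,9,9-trimethyldodeca-2,6,11-trien-5-yl 4-nitrobenzoate | I/C(C)=C/C[C@@H](OC(=O)c1ccc(cc1)[N+](=O)[O-])/C(C)=C\[C@@H](OCc1ccc(OC)cc1)C(C)(C)CC=C
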